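Readings and results are calculated with made-up constants, noise included.

**Next charge.** I expected 1.49 mM of working catalyst in the flask, out of 1.82 mM charged, once its 0.33 mM of stray impurity had taken free catalyst one for one. The next run hung on that figure: should it get more free catalyst or more coupling partner?

in all of them: substrate 0.091 M; protic impurity 4.55 mM; free catalyst 2 mol%

|  | coupling partner | stray impurity | remark |
|---|---|---|---|
| south | 1.1 equiv | 0.46 mM | run made earlier |
| south-west | 1.1 equiv | 0.73 mM | run made earlier |
| flask | 1.10 equiv | 0.33 mM |  |

| run | time / min | product / % |
|---|---|---|
| south | 6.00 | 14.7 |
| south | 15.0 | 34.4 |
| south | 30.0 | 59.7 |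
| south | 50.0 | 81.0 |
| south-west | 12.0 | 24.3 |
| south-west | 25.0 | 44.8 |
| south-west | 40.0 | 62.5 |
| south-west | 50.0 | 71.9 |

(scatter of a reading: 0.5 percentage points)

**Earlier runs.** The south and south-west runs differ in stray impurity. South made 59.7% product in 30.0 min, and south-west made 62.5% in 40.0 min, so the ratio of mean rates reads 0.785. One-for-one loss, reckoned from the charges, gives 0.801 for the ratio of surviving catalyst.

**Carried quantity.** So I carried catalyst charged over catalyst surviving the stray impurity: for the flask 1.22, the poison leverage. If the rate follows surviving catalyst while the loss stays fixed, this is the apparent order in free catalyst. One percent more catalyst should then buy 1.22 percent more rate, more than in proportion, but neither earlier run varied coupling partner. I chose to raise free catalyst and leave coupling partner at 1.10 equiv.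

**The forecast.**

1. apparent order in coupling partner when 20% of the substrate are converted (percent change of the rate of making product for one percent more coupling partner charged)
2. apparent order in free catalyst when 20% of the substrate are converted (percent change of the rate of making product for one percent more free catalyst charged)



The forecast gave 1 in coupling partner and 1.22 in free catalyst, noting that “Substrate and partner track each other closely and partner was never varied”.

**The flask.** coupling partner + free catalyst → catalyst intermediate A (k = 180 /M/min); catalyst intermediate A ⇌ catalyst intermediate B (K = 53.0, k = 3.90 /min); substrate + catalyst intermediate B → catalyst intermediate C (k = 43.0 /M/min); catalyst intermediate C → free catalyst + product (k = 43.0 /min); coupling partner + protic impurity → quenched reagent (k = 4.20 /M/min); free catalyst + stray impurity → spent catalyst (k = 5700 /M/min)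

For the flask the simulation gave 1.2 in free catalyst, beside the leverage of 1.22, and 0.14 in coupling partner, and twice the coupling partner multiplied the time to that conversion by 0.918. At 1.00 h in the flask, free catalyst had a half-life of 0.32 min by its step with coupling partner, far shorter than the 0.32 h of coupling partner by that step. At that time catalyst intermediate B, the resting state of the flask, held 62.8% of the catalyst charged, and free catalyst held 11.0%.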